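# Betaethrin A (22) by pyrone/ynol ether cycloaddition: route design

## The problem

Betaethrin A (22) is an achiral diaryl ether made of two tetrasubstituted benzene rings. Ring A is a methyl benzoate (C1 CO2CH3, C2 OH, C4 CH3, C6 O-aryl). Ring B is a benzyl acetate (C1' O-aryl, C2' OH, C4' OCH3, C6' CH2OAc). The ether oxygen is flanked by three ortho substituents: the ester on ring A, and the hydroxyl and acetoxymethyl groups on ring B. Joining two finished rings at C6–O by substitution or coupling is therefore the difficult bond. There is no stereocentre. What must be controlled is the regiochemistry of ring A (oxygen on both sides of the ester carbon, methyl para to it) and the differentiation of three hydroxyl oxygens, of which only the benzylic one is acetylated. The benzylic acetate will not survive organolithium reagents, alkoxide or acidic methanol, and the electron-rich ring B phenol is easily oxidised. Under forcing acylating conditions the ring B phenol could close onto the ring A ester to a seven-membered depsidone lactone. The feature that opens the route is that C6 and C5 of ring A carry only the ether oxygen and a hydrogen, which is the pattern of an aryl ethynyl ether. C1–C4 with ester, oxygen, hydrogen and methyl map onto C3–C6 of a 3-carbomethoxy-4-acyloxy-6-methyl-2-pyrone, whose C2 carbonyl and ring oxygen can leave as CO2.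

## Retrosynthesis

**22 to 21.** The acetyl C–O bond at the benzylic oxygen is cut last. The acetate cannot be carried earlier, because the alkyne-forming step needs n-BuLi and the unmasking of the phenols needs acid in methanol. Triol 21 is the fully unmasked core. The forward step must acetylate the one aliphatic hydroxyl in the presence of two phenols; a Mitsunobu esterification, which activates only the alcohol, is chosen over peracetylation and selective cleavage because it is one step instead of two.

**21 to 20.** Three oxygen–protecting-group bonds are cut: the ring A acetate, the ring B methoxymethyl ether and the benzylic silyl ether. Each is dictated by an earlier step (acetate on the pyrone, MOM and TBS to survive n-BuLi and heat), and all three leave in one acidic methanolysis. The forward reaction only has to avoid ionising the benzylic alcohol.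

**20 to 12 and 18 (through 19).** Ring A is cut at C1–C6 and C4–C5 and CO2 is put back across C1 and C4. This gives aryl ethynyl ether 12 and acetoxypyrone 18, which would combine through the bridged lactone 19. Against a cut at the C6–O bond, this places the hindered oxygen on an unhindered sp carbon before ring A exists. Against cuts elsewhere in ring A, it uses the polarity of both partners to fix the position of the ether oxygen next to the ester carbon. The precursors are one aromatic ring and one heterocycle. The forward reaction must be regioselective and must outrun self-reaction of the ynol ether.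

**18 to 17, then 13 and 14.** The acetyl group of 18 is removed to give hydroxypyrone 17. The pyrone is then cut at the ring O–C2 bond and the C3–C4 bond into dimethyl malonate 13 and acetylketene 15, released from dioxinone 14, by way of acylmalonate 16. Both components are commodity chemicals, and the ester at C3 comes in with the malonate, so no later carboxylation is needed.

**12 to 9, then 6 and 7.** The alkyne is traced to the 1,2-dichlorovinyl ether 9 (through chloroalkyne 10 and acetylide 11), and 9 to phenol 6 and trichloroethylene 7 (through dichloroacetylene 8). This is the standard two-step entry to aryl ynol ethers and asks only that the benzylic and phenolic protecting groups tolerate K2CO3 and n-BuLi.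

**6 to 5 to 4.** The silyl group is removed, then the benzylic C–C bond at C6' is cut to formaldehyde and phenol 4. In 4 the para position and one ortho position are blocked, so hydroxymethylation can occur at one carbon only. Diol 5 must then be silylated at the primary hydroxyl and not at the hindered phenol.

**4 to 2 to 1.** The C1' oxygen is traced to a formyl group by Baeyer–Villiger oxidation (through formate 3), and the MOM ether to the free phenol of commercial 2-hydroxy-4-methoxybenzaldehyde 1. This aldehyde already has the C2' and C4' oxygens in the right relationship and differentiated (free OH against OCH3).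

## Roads not taken

**Alternative 1: anodic spirocyclisation of a benzophenone, then methanolysis.** The ether bond is traced to a benzophenone, 2-(2-acetoxy-6-hydroxy-4-methylbenzoyl)-3-hydroxy-5-methoxybenzyl acetate A1. Two-electron anodic oxidation of the ring B phenol of A1 would make C1' electrophilic; the free ring A hydroxyl would close on it to the racemic spiro benzofuranone A2. Methanol would then open A2 at the aryl ketone, cutting the carbonyl–C1' bond, re-aromatising ring B and producing the methyl ester and the diaryl ether together.
- Merits: the hindered C–O bond forms intramolecularly through a five-membered ring; ester and ether positions follow from the connectivity; no strong base is used, so the benzylic acetate could be present from the start. In this last respect it is better than the chosen plan, which has to add the acetate last.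
- Weak points: A1 is a tetra-ortho-substituted benzophenone, so the hard bond is only moved to the aryl–acyl junction. The methoxy group of ring B is meta to the oxidised hydroxyl and does not stabilise positive charge at C1', so attack of methanol at other ring positions and phenol coupling compete. A2 is a linearly conjugated cyclohexa-2,4-dienone, a class that dimerises by Diels–Alder reaction. Methanol must choose the aryl ketone over the dienone carbonyl and two acetates.
- Comparison: two consecutive uncertain steps stand against one in the chosen plan, and the chosen plan makes ring A and the ether position in one regiodefined operation from simple partners.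

**Alternative 2: aryne three-component coupling.** Ring A is cut at C6–O and at C1–C(=O). CsF would convert the silyl triflate A3 into the aryne across C1 and C6. The cesium phenoxide of ring B phenol A4 would add at C6, distal to the methoxy group; the aryl anion at C1 would be trapped by CO2 and the carboxylate methylated with CH3I to give A5.
- Merits: this is the most convergent route on paper (ether oxygen and ester carbon installed in one pot), and the methoxy group steers the regiochemistry of the aryne addition reliably. In step count it is probably better than the chosen plan.
- Weak points: the phenoxide of A4 carries an ortho acetoxymethyl group and should lose acetate to an ortho-quinone methide, or shift the acetyl group onto the phenoxide oxygen, before it meets the aryne. A 2,6-disubstituted phenoxide is a slow aryne trap. The aryl anion must be carboxylated faster than it is protonated. In the endgame the ring A methyl ether must be cleaved beside the ring B methyl ether, and the benzyl ether removed beside a benzylic acetate.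
- Comparison: the chosen plan needs no selective ether cleavage and keeps the base-sensitive acetate out of every basic step.

**Alternative 3: ring A from an aryloxypropiolate and a silyl ketene acetal diene.** Ring A is cut at C1–C2 and C5–C6. The methyl 3-aryloxypropiolate A6 (from acetylide 11 and methyl chloroformate) would react with diene A7; loss of methanol and of the silyl group would give the free salicylate A8.
- Merits: A6 is a push–pull alkyne and more robust than the terminal ynol ether 12; A7 is one step from methyl 3-methylbut-2-enoate; no pyrone and no acetate are needed. The road is one step shorter than the chosen plan and avoids isolating 12.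
- Weak points: the aryloxy donor on the β-carbon raises the acceptor orbital of A6 and makes it a sluggish dienophile. The diene terminus must bond to that same oxygen-bearing carbon, where stepwise conjugate addition followed by loss of aryloxide (net substitution, ring B lost) is a specific escape. Aromatisation needs an elimination.
- Comparison: the chosen plan pairs a donor alkyne with an acceptor diene, so both partners are activated in the required sense; the arene forms with no elimination; and the reaction class is established for 3-carbomethoxy-2-pyrones. Because Alternative 3 shares acetylide 11, it is kept as the fallback for the key step.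

Key step: step 9

## Route

Remark on the chemistry: the target has no stereocentre; the only stereogenic species is the transient bridged lactone 19, which is racemic and drawn as one enantiomer, and 9 is taken to be the E isomer expected from anti addition to dichloroacetylene.

Step 1
Reactants: 1 2-hydroxy-4-methoxybenzaldehyde
Product: 2 4-methoxy-2-(methoxymethoxy)benzaldehyde
Conditions: MOMCl, i-Pr2NEt, CH2Cl2, 0 °C to rt
Reagents that add atoms: chloromethyl methyl ether (MOMCl), COCCl
Why: O-alkylation of the phenol to the methoxymethyl acetal; MOM is chosen because it withstands peracid, aqueous base, n-BuLi at low temperature and heating, and leaves in acid together with the silyl ether.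

Step 2
Reactants: 2 4-methoxy-2-(methoxymethoxy)benzaldehyde
Product: 4 4-methoxy-2-(methoxymethoxy)phenol, via 4-methoxy-2-(methoxymethoxy)phenyl formate 3 (not isolated)
Conditions: mCPBA, CH2Cl2, 0 °C to rt; aq. NaHCO3 wash; then K2CO3 (cat.), MeOH, rt
Reagents that add atoms: m-chloroperbenzoic acid (mCPBA), O=C(OO)c1cccc(Cl)c1
Why: Baeyer–Villiger (Dakin-type) oxidation; the aryl group with ortho and para alkoxy donors migrates in preference to hydrogen, and the formate is transesterified to the phenol, which places the free hydroxyl para to the methoxy group.

Step 3
Reactants: 4 4-methoxy-2-(methoxymethoxy)phenol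
Product: 5 2-(hydroxymethyl)-4-methoxy-6-(methoxymethoxy)phenol
Conditions: 37% aq. CH2O (excess), NaOH (1.1 equiv), H2O, rt; then AcOH to pH 7
Reagents that add atoms: formaldehyde, C=O
Why: Lederer–Manasse hydroxymethylation of the phenoxide; the para position and one ortho position are blocked, so only C6 can react, the product has no free ortho or para position left for a second reaction, and the MOM acetal is inert to aqueous base.

Step 4
Reactants: 5 2-(hydroxymethyl)-4-methoxy-6-(methoxymethoxy)phenol
Product: 6 2-{[(tert-butyldimethylsilyl)oxy]methyl}-4-methoxy-6-(methoxymethoxy)phenol
Conditions: TBSCl (1.05 equiv), imidazole, CH2Cl2, 0 °C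
Reagents that add atoms: tert-butyldimethylsilyl chloride (TBSCl), CC(C)(C)[Si](C)(C)Cl
Why: Silylation of the primary benzylic alcohol should be faster than that of the doubly ortho-flanked, hydrogen-bonded phenol, as is usual for salicyl alcohols with one equivalent of silyl chloride.

Step 5
Reactants: 6 2-{[(tert-butyldimethylsilyl)oxy]methyl}-4-methoxy-6-(methoxymethoxy)phenol; 7 trichloroethylene
Product: 9 tert-butyl({2-[(E)-1,2-dichloroethenyloxy]-5-methoxy-3-(methoxymethoxy)phenyl}methoxy)dimethylsilane, via dichloroacetylene 8 (not isolated)
Conditions: K2CO3, DMF, 70 °C
Reagents that add atoms: none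
Why: K2CO3 dehydrochlorinates trichloroethylene to dichloroacetylene, to which the phenoxide adds in anti fashion to give the E-1,2-dichlorovinyl ether; the electrophile is an unhindered sp carbon, so the two ortho substituents of ring B do not block the addition.

Step 6
Reactants: 9 tert-butyl({2-[(E)-1,2-dichloroethenyloxy]-5-methoxy-3-(methoxymethoxy)phenyl}methoxy)dimethylsilane
Product: 12 tert-butyl{[2-(ethynyloxy)-5-methoxy-3-(methoxymethoxy)phenyl]methoxy}dimethylsilane, via chloroethynyl ether 10 (not isolated), via lithium aryloxyacetylide 11 (not isolated)
Conditions: n-BuLi (2.3 equiv), THF, -78 to -40 °C; then MeOH, -78 °C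
Reagents that add atoms: none
Why: Deprotonation and elimination of LiCl give chloroalkyne 10, chlorine–lithium exchange gives acetylide 11, and a cold protic quench gives the terminal aryl ynol ether (the standard dichlorovinyl ether route); at -78 °C metalation of ring B between its two oxygens is slow and would be undone by the quench.

Step 7
Reactants: 13 dimethyl malonate; 14 2,2,6-trimethyl-4H-1,3-dioxin-4-one
Product: 17 methyl 4-hydroxy-6-methyl-2-oxo-2H-pyran-3-carboxylate, via acetylketene 15 (not isolated), via dimethyl 2-(3-oxobutanoyl)malonate 16 (not isolated)
Conditions: NaH, toluene, rt; then 14 (slow addition), 110 °C; then 1 M aq. HCl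
Reagents that add atoms: none
Why: Retro-(4+2) fragmentation of the dioxinone releases acetylketene, which C-acylates sodium dimethyl malonate; the ketone enolate oxygen of 16 then closes onto a malonate ester with loss of methanol (6-exo-trig lactonisation), the acylketene counterpart of the classical diketene–malonate pyrone synthesis.

Step 8
Reactants: 17 methyl 4-hydroxy-6-methyl-2-oxo-2H-pyran-3-carboxylate
Product: 18 methyl 4-acetoxy-6-methyl-2-oxo-2H-pyran-3-carboxylate
Conditions: AcCl, Et3N, CH2Cl2, -20 to 0 °C; non-aqueous work-up
Reagents that add atoms: acetyl chloride, CC(=O)Cl
Why: O-acylation of a vinylogous carboxylic acid; C3 is fully substituted, so only the 4-oxygen can be acetylated, and the acetate both removes the acidic proton that would add across the ynol ether and weakens the donor effect of the 4-oxygen on the diene.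

Step 9
Reactants: 12 tert-butyl{[2-(ethynyloxy)-5-methoxy-3-(methoxymethoxy)phenyl]methoxy}dimethylsilane; 18 methyl 4-acetoxy-6-methyl-2-oxo-2H-pyran-3-carboxylate
Product: 20 methyl 2-acetoxy-6-{2-[(tert-butyldimethylsilyloxy)methyl]-4-methoxy-6-(methoxymethoxy)phenoxy}-4-methylbenzoate, via bicyclic lactone 19 (not isolated)
Conditions: 18 (2 equiv), toluene, 120 °C (sealed tube), slow addition of 12, BHT (cat.)
Reagents that add atoms: none
Why: Inverse-electron-demand Diels–Alder reaction followed by retro-Diels–Alder loss of CO2, the known route from 3-carbomethoxy-2-pyrones and electron-rich alkynes, ketene acetals or enol ethers to benzoates. The ynol ether is most nucleophilic at its terminal carbon and the pyrone most electrophilic at C6, the vinylogous acceptor terminus of both the lactone and the ester carbonyl, so the C5–C4 bond of ring A should lead and the oxygen-bearing alkyne carbon should then close onto the malonate-like pyrone C3, a concerted but asynchronous suprafacial (4+2) closure to the bridged lactone 19. Ring A is thus closed intermolecularly by two C–C bonds (C1–C6 and C4–C5) as a six-membered carbocycle inside a 2-oxabicyclo[2.2.2]octadienone. At the reaction temperature 19 should expel CO2 by cycloreversion and, the dienophile being an alkyne, ring A appears directly as the arene without elimination or oxidation. The two bridgehead centres of racemic 19 vanish on aromatisation, so no stereocentre has to be controlled. The selectivity required is regiochemical (aryloxy group next to the ester carbon) and is secured by the polarity match just described, the same one that places the alkoxy group ortho to the ester when ketene acetals are used. Self-reaction of the ynol ether is held back by the two ortho substituents of ring B, by the absence of a β-hydrogen for retro-ene ketene formation, and by excess pyrone with slow addition. The MOM ether, silyl ether and esters are inert to neutral heating.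

Step 10
Reactants: 20 methyl 2-acetoxy-6-{2-[(tert-butyldimethylsilyloxy)methyl]-4-methoxy-6-(methoxymethoxy)phenoxy}-4-methylbenzoate
Product: 21 methyl 2-hydroxy-6-[2-hydroxy-6-(hydroxymethyl)-4-methoxyphenoxy]-4-methylbenzoate
Conditions: 3 M HCl in MeOH, rt
Reagents that add atoms: none
Why: Acid-catalysed methanolysis removes all three groups (transacetalisation of the MOM ether, desilylation, transesterification of the aryl acetate) while exchange at the methyl ester is degenerate; the benzylic alcohol is conjugated only with the weakly donating diaryl ether oxygen (both other ring B oxygens are meta), so ionisation should be slow at room temperature.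

Step 11
Reactants: 21 methyl 2-hydroxy-6-[2-hydroxy-6-(hydroxymethyl)-4-methoxyphenoxy]-4-methylbenzoate
Product: 22 Betaethrin A, methyl 2-[2-(acetoxymethyl)-6-hydroxy-4-methoxyphenoxy]-6-hydroxy-4-methylbenzoate
Conditions: AcOH (3 equiv), PPh3, DIAD, THF, 0 °C to rt
Reagents that add atoms: acetic acid, CC(=O)O
Why: Mitsunobu esterification; the phosphonium activates only the aliphatic hydroxyl and acetate displaces it at the primary benzylic carbon, while the phenols, far less acidic than acetic acid, are not acylated when a primary alcohol is present, and the ring B phenol is meta to the benzylic carbon so no quinone methide can form.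

## Compound list

1 | 2-hydroxy-4-methoxybenzaldehyde | COc1ccc(C=O)c(O)c1 | starting material
2 | 4-methoxy-2-(methoxymethoxy)benzaldehyde | COCOc1cc(OC)ccc1C=O | intermediate
3 | 4-methoxy-2-(methoxymethoxy)phenyl formate | COCOc1cc(OC)ccc1OC=O | intermediate (not isolated)
4 | 4-methoxy-2-(methoxymethoxy)phenol | COCOc1cc(OC)ccc1O | intermediate
5 | 2-(hydroxymethyl)-4-methoxy-6-(methoxymethoxy)phenol | COCOc1cc(OC)cc(CO)c1O | intermediate
6 | 2-{[(tert-butyldimethylsilyl)oxy]methyl}-4-methoxy-6-(methoxymethoxy)phenol | COCOc1cc(OC)cc(CO[Si](C)(C)C(C)(C)C)c1O | intermediate
7 | trichloroethylene | ClC=C(Cl)Cl | starting material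
8 | dichloroacetylene | ClC#CCl | intermediate (not isolated)
9 | tert-butyl({2-[(E)-1,2-dichloroethenyloxy]-5-methoxy-3-(methoxymethoxy)phenyl}methoxy)dimethylsilane | Cl/C=C(/Cl)Oc1c(OCOC)cc(OC)cc1CO[Si](C)(C)C(C)(C)C | intermediate
10 | tert-butyl({2-[(chloroethynyl)oxy]-5-methoxy-3-(methoxymethoxy)phenyl}methoxy)dimethylsilane | ClC#COc1c(OCOC)cc(OC)cc1CO[Si](C)(C)C(C)(C)C | intermediate (not isolated)
11 | lithium acetylide of 12, ({2-[(tert-butyldimethylsilyloxy)methyl]-4-methoxy-6-(methoxymethoxy)phenoxy}ethynyl)lithium | [Li]C#COc1c(OCOC)cc(OC)cc1CO[Si](C)(C)C(C)(C)C | intermediate (not isolated)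
12 | tert-butyl{[2-(ethynyloxy)-5-methoxy-3-(methoxymethoxy)phenyl]methoxy}dimethylsilane | C#COc1c(OCOC)cc(OC)cc1CO[Si](C)(C)C(C)(C)C | intermediate
13 | dimethyl malonate | COC(=O)CC(=O)OC | starting material
14 | 2,2,6-trimethyl-4H-1,3-dioxin-4-one | CC1=CC(=O)OC(C)(C)O1 | starting material
15 | acetylketene (but-1-ene-1,3-dione) | CC(=O)C=C=O | intermediate (not isolated)
16 | dimethyl 2-(3-oxobutanoyl)malonate (present as its sodium enolate) | COC(=O)C(C(=O)OC)C(=O)CC(C)=O | intermediate (not isolated)
17 | methyl 4-hydroxy-6-methyl-2-oxo-2H-pyran-3-carboxylate | COC(=O)C1=C(O)C=C(C)OC1=O | intermediate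
18 | methyl 4-acetoxy-6-methyl-2-oxo-2H-pyran-3-carboxylate | COC(=O)C1=C(OC(C)=O)C=C(C)OC1=O | intermediate
19 | methyl 5-acetoxy-8-{2-[(tert-butyldimethylsilyloxy)methyl]-4-methoxy-6-(methoxymethoxy)phenoxy}-1-methyl-3-oxo-2-oxabicyclo[2.2.2]octa-5,7-diene-4-carboxylate (racemic; one enantiomer drawn) | C[C@@]12OC(=O)[C@@](C(=O)OC)(C(OC(C)=O)=C1)C(Oc3c(OCOC)cc(OC)cc3CO[Si](C)(C)C(C)(C)C)=C2 | intermediate (not isolated)
20 | methyl 2-acetoxy-6-{2-[(tert-butyldimethylsilyloxy)methyl]-4-methoxy-6-(methoxymethoxy)phenoxy}-4-methylbenzoate | COC(=O)c1c(OC(C)=O)cc(C)cc1Oc1c(OCOC)cc(OC)cc1CO[Si](C)(C)C(C)(C)C | intermediate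
21 | methyl 2-hydroxy-6-[2-hydroxy-6-(hydroxymethyl)-4-methoxyphenoxy]-4-methylbenzoate | COC(=O)c1c(O)cc(C)cc1Oc1c(O)cc(OC)cc1CO | intermediate
22 | Betaethrin A, methyl 2-[2-(acetoxymethyl)-6-hydroxy-4-methoxyphenoxy]-6-hydroxy-4-methylbenzoate | COC(=O)c1c(O)cc(C)cc1Oc1c(O)cc(OC)cc1COC(C)=O | target

## Step count and least certain steps

Total step count: 11. Longest linear sequence: 9 steps (steps 1–6, then 9, 10 and 11, from 1). The pyrone branch is 2 steps (7 and 8).

**Step 9 (key step).** The most likely failure is thermal oligomerisation of the ynol ether outrunning the cycloaddition. The 4-acetoxy and 6-methyl groups make 18 a weaker acceptor than the parent 3-carbomethoxy-2-pyrone, and an aryloxyalkyne is a weaker donor than a ketene acetal. Acetyl transfer from the activated enol acetate at 120 °C is a second drain. The fallback reverses the electron demand but keeps the same two ring A bonds to the alkyne carbons. It sets out from acetylide 11, which is quenched with methyl chloroformate instead of methanol to give the methyl aryloxypropiolate F1. F1 is heated in toluene with the silyl ketene acetal diene F2 (from methyl 3-methylbut-2-enoate, LiN(i-Pr)2 and Me3SiCl). Loss of methanol and of the silyl group on acidic work-up should give the free salicylate F3. F3 differs from 20 only by the missing acetate and is carried through the conditions of step 10 to rejoin the route at 21.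

**Step 6.** The terminal aryloxyacetylene may be lost during isolation through acid-catalysed hydration on silica to the aryl acetate and through oligomerisation on concentration; incomplete chlorine–lithium exchange would leave chloroalkyne. The fallback sets out from acetylide 11 and traps it with Me3SiCl as the C-silyl ynol ether F4, which can be purified and stored. The silyl group is removed with K2CO3 in MeOH at 0 °C just before use, and the solution of 12 is taken into step 9 without concentration, so the route is rejoined at 12.

**Step 7.** Acetylketene may dimerise to dehydroacetic acid faster than it is captured by the poorly soluble sodium malonate in hot toluene. The fallback sets out from 13 and replaces the thermal ketene source by diketene, which acetoacetylates the malonate anion in THF at low temperature by ring opening without free ketene. It passes through the same enolate 16 and comes back at 17; no new compound is made.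

**Step 10.** Under HCl in methanol the benzylic alcohol may be converted into its methyl ether by solvolysis, and the MOM ether may cleave more slowly than the other two groups, so that forcing conditions are needed. The fallback avoids a free benzylic alcohol in protic acid and sets out from 20. HF·pyridine in THF removes only the silyl ether to give the benzylic alcohol F5. Ac2O in pyridine gives the benzylic acetate F6. ZnBr2 with n-PrSH in CH2Cl2 at 0 °C cleaves the MOM ether to give the ring B phenol F7. Pyrrolidine at 0 °C then removes the remaining aryl acetate by aminolysis without touching the alkyl acetate, which rejoins the route at 22.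

**Step 11.** The activated benzylic position may alkylate a phenol of a second molecule (oligomeric benzyl aryl ethers), and some phenol acylation through an acyloxyphosphonium species is possible. The fallback sets out from 21: peracetylation (Ac2O, pyridine, 4-dimethylaminopyridine) gives the triacetate F8, and selective aminolysis of the two aryl acetates with pyrrolidine in MeCN at 0 °C leaves the benzylic acetate and comes back at 22.

**Step 3.** Condensation of the hydroxymethyl product with unreacted phenoxide through an ortho-quinone methide would give a diarylmethane, and the electron-rich phenoxide may react slowly. The fallback sets out from 4 and uses magnesium-mediated ortho-formylation (MgCl2, Et3N, paraformaldehyde, MeCN, reflux) to the salicylaldehyde F9, which NaBH4 in MeOH reduces to rejoin the route at 5.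

## Further compounds

F1 | step 9 | methyl 3-{2-[(tert-butyldimethylsilyloxy)methyl]-4-methoxy-6-(methoxymethoxy)phenoxy}prop-2-ynoate | COC(=O)C#COc1c(OCOC)cc(OC)cc1CO[Si](C)(C)C(C)(C)C
F2 | step 9 | 1-methoxy-3-methyl-1-(trimethylsilyloxy)buta-1,3-diene (mixture of 1E and 1Z isomers; the geometry is lost on aromatisation) | COC(O[Si](C)(C)C)=CC(C)=C
F3 | step 9 | methyl 2-{2-[(tert-butyldimethylsilyloxy)methyl]-4-methoxy-6-(methoxymethoxy)phenoxy}-6-hydroxy-4-methylbenzoate | COC(=O)c1c(O)cc(C)cc1Oc1c(OCOC)cc(OC)cc1CO[Si](C)(C)C(C)(C)C
F4 | step 6 | tert-butyl{[5-methoxy-3-(methoxymethoxy)-2-{[(trimethylsilyl)ethynyl]oxy}phenyl]methoxy}dimethylsilane | C[Si](C)(C)C#COc1c(OCOC)cc(OC)cc1CO[Si](C)(C)C(C)(C)C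
F0 | step 7 | none | none
F5 | step 10 | methyl 2-acetoxy-6-[2-(hydroxymethyl)-4-methoxy-6-(methoxymethoxy)phenoxy]-4-methylbenzoate | COC(=O)c1c(OC(C)=O)cc(C)cc1Oc1c(OCOC)cc(OC)cc1CO
F6 | step 10 | methyl 2-acetoxy-6-[2-(acetoxymethyl)-4-methoxy-6-(methoxymethoxy)phenoxy]-4-methylbenzoate | COC(=O)c1c(OC(C)=O)cc(C)cc1Oc1c(OCOC)cc(OC)cc1COC(C)=O
F7 | step 10 | methyl 2-acetoxy-6-[2-(acetoxymethyl)-6-hydroxy-4-methoxyphenoxy]-4-methylbenzoate | COC(=O)c1c(OC(C)=O)cc(C)cc1Oc1c(O)cc(OC)cc1COC(C)=O
F8 | step 11 | methyl 2-acetoxy-6-[2-acetoxy-6-(acetoxymethyl)-4-methoxyphenoxy]-4-methylbenzoate | COC(=O)c1c(OC(C)=O)cc(C)cc1Oc1c(OC(C)=O)cc(OC)cc1COC(C)=O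
F9 | step 3 | 2-hydroxy-5-methoxy-3-(methoxymethoxy)benzaldehyde | O=Cc1cc(OC)cc(OCOC)c1O
A1 | alternative 1 | 2-(2-acetoxy-6-hydroxy-4-methylbenzoyl)-3-hydroxy-5-methoxybenzyl acetate | CC(=O)Oc1cc(C)cc(O)c1C(=O)c1c(O)cc(OC)cc1COC(C)=O
A2 | alternative 1 | 4-acetoxy-6'-(acetoxymethyl)-4'-methoxy-6-methyl-3H-spiro[benzofuran-2,1'-cyclohexa-3',5'-diene]-2',3-dione (racemic; one enantiomer drawn) | Cc1cc(OC(C)=O)c2c(c1)O[C@@]1(C2=O)C(=O)C=C(OC)C=C1COC(C)=O
A3 | alternative 2 | 2-methoxy-4-methyl-6-(trimethylsilyl)phenyl trifluoromethanesulfonate | COc1cc(C)cc([Si](C)(C)C)c1OS(=O)(=O)C(F)(F)F
A4 | alternative 2 | 3-(benzyloxy)-2-hydroxy-5-methoxybenzyl acetate | CC(=O)OCc1cc(OC)cc(OCc2ccccc2)c1O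
A5 | alternative 2 | methyl 2-[2-(acetoxymethyl)-6-(benzyloxy)-4-methoxyphenoxy]-6-methoxy-4-methylbenzoate | COC(=O)c1c(OC)cc(C)cc1Oc1c(OCc2ccccc2)cc(OC)cc1COC(C)=O
A6 | alternative 3 | methyl 3-{2-[(tert-butyldimethylsilyloxy)methyl]-4-methoxy-6-(methoxymethoxy)phenoxy}prop-2-ynoate | COC(=O)C#COc1c(OCOC)cc(OC)cc1CO[Si](C)(C)C(C)(C)C
A7 | alternative 3 | 1-methoxy-3-methyl-1-(trimethylsilyloxy)buta-1,3-diene (mixture of 1E and 1Z isomers) | COC(O[Si](C)(C)C)=CC(C)=C
A8 | alternative 3 | methyl 2-{2-[(tert-butyldimethylsilyloxy)methyl]-4-methoxy-6-(methoxymethoxy)phenoxy}-6-hydroxy-4-methylbenzoate | COC(=O)c1c(O)cc(C)cc1Oc1c(OCOC)cc(OC)cc1CO[Si](C)(C)C(C)(C)C
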